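**Plan** (prostanoid numbering: C1 ester carbon, ring C8–C12, C9 carbonyl, C20 methyl)
Retrosynthesis: the C10–I bond, the C7 acetate and the C9 carbonyl are taken off first. The C5=C6 alkene is then cut (Wittig), so that C6 becomes the carbonyl of a lactone O–C6–C7–C8–C12. Removal of the C7 hydroxyl and of the C10=C11 alkene leads to an iodolactone, which is cut at C12–O and C11–I to a cyclopent-2-enylacetic acid. That acid is cut at C7–C8 (Claisen) to a 2-octenyl-4-hydroxycyclopentenone, and this ring goes back to furfural.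
Forward: the carbocycle arises first by furylcarbinol rearrangement with the C13–C20 chain attached. C6–C7 are joined to C8 by Ireland–Claisen rearrangement, and the lactone ring is closed by iodolactonisation. The C1–C5 chain is joined last by Wittig opening of the lactol, followed by acetylation, C9 oxidation and C10 iodination.
Enabling feature: the C12 hydroxyl and the C7 branch on C8 are cis on the ring C8–C12, so a C6 carboxyl on that branch reaches the C12 oxygen through a five-membered lactone ring and later becomes the C6 alkene carbon.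
Stereochemistry: a lipase resolution fixes C9 (S). It is relayed to C11 by cis-selective Luche reduction, to C8 by the suprafacial Claisen shift, to C12 by the cis-fused anti iodolactonisation and to C7 by convex-face enolate hydroxylation. The Z alkenes come from Lindlar reduction and a Z-selective Wittig reaction.

Key step: step 11

Assumption: porcine pancreatic lipase acylates the (R)-enantiomer of hydroxy enone 10, as is usual for 4-hydroxy-2-alkylcyclopent-2-enones, so that the (S)-alcohol 11 is the enantiomer left unreacted.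

**Step 1**
Reactants: 1 furfural; 2 propargyl bromide
Product: 3 rac-1-(furan-2-yl)but-3-yn-1-ol
Conditions: Zn dust, THF/sat. aq NH4Cl, 0 °C to rt
Reagents that add atoms: none
Why: Barbier propargylation at the zinc surface should transfer the propargyl unit of 2 to the aldehyde with allylic transposition, which for the unsubstituted bromide gives the homopropargylic alcohol; the racemic carbinol centre is erased in step 3.

**Step 2**
Reactants: 3 rac-1-(furan-2-yl)but-3-yn-1-ol; 4 1-iodopentane
Product: 6 rac-1-(furan-2-yl)non-3-yn-1-ol, via dilithio alkoxide acetylide 5 (not isolated)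
Conditions: n-BuLi (2.1 equiv), THF, −78 to −20 °C; then 4, DMPU, −20 °C to rt; H2O
Reagents that add atoms: none
Why: Acetylide alkylation: of the two anionic sites in 5 the sp carbanion is far more nucleophilic than the lithium alkoxide, so the primary iodide should be attacked at carbon (SN2) in the dipolar cosolvent.

**Step 3**
Reactants: 6 rac-1-(furan-2-yl)non-3-yn-1-ol
Product: 7 rac-trans-4-hydroxy-5-(oct-2-yn-1-yl)cyclopent-2-en-1-one
Conditions: ZnCl2, dioxane/H2O, reflux
Reagents that add atoms: water, O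
Why: Piancatelli rearrangement: Lewis-acid-assisted ionisation of the furylcarbinol, addition of water at C5 of the furan, ring opening and conrotatory 4π electrocyclisation should give the 4,5-trans hydroxy enone as the racemate.

**Step 4**
Reactants: 7 rac-trans-4-hydroxy-5-(oct-2-yn-1-yl)cyclopent-2-en-1-one
Product: 9 rac-4-hydroxy-2-(oct-2-yn-1-yl)cyclopent-2-en-1-one, via dihydroxy ketone 8 (not isolated)
Conditions: Na2HPO4/NaH2PO4 buffer (pH 8), dioxane/H2O, 50 °C
Reagents that add atoms: water, O
Why: Base-mediated isomerisation known for 5-substituted 4-hydroxycyclopentenones: conjugate addition of water gives 8 and E1cB loss of the original hydroxyl group places the enone on the alkyl-bearing carbon, the more substituted and more stable enone.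

**Step 5**
Reactants: 9 rac-4-hydroxy-2-(oct-2-yn-1-yl)cyclopent-2-en-1-one
Product: 10 rac-4-hydroxy-2-[(Z)-oct-2-en-1-yl]cyclopent-2-en-1-one
Conditions: H2 (1 atm), Pd/CaCO3 poisoned with Pb(OAc)2, quinoline, EtOAc, rt
Reagents that add atoms: none
Why: Lindlar semihydrogenation adds hydrogen syn to the alkyne on the poisoned surface and should stop at the Z alkene (the future C14=C15) without touching the conjugated, trisubstituted ring alkene.

**Step 6**
Reactants: 10 rac-4-hydroxy-2-[(Z)-oct-2-en-1-yl]cyclopent-2-en-1-one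
Product: 11 (S)-4-hydroxy-2-[(Z)-oct-2-en-1-yl]cyclopent-2-en-1-one
Conditions: porcine pancreatic lipase, vinyl acetate, rt, taken past half conversion; chromatography
Reagents that add atoms: none
Why: Lipase-catalysed kinetic resolution by irreversible transesterification with an enol ester should acetylate the (R)-alcohol and leave the (S)-alcohol, which is separated from the acetate; this sets C9, the centre from which all others are relayed.

**Step 7**
Reactants: 11 (S)-4-hydroxy-2-[(Z)-oct-2-en-1-yl]cyclopent-2-en-1-one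
Product: 12 (S)-4-[(tert-butyldimethylsilyl)oxy]-2-[(Z)-oct-2-en-1-yl]cyclopent-2-en-1-one
Conditions: t-BuMe2SiCl, imidazole, DMF, 0 °C to rt
Reagents that add atoms: tert-butyldimethylsilyl chloride, CC(C)(C)[Si](C)(C)Cl
Why: Standard silylation of the secondary alcohol masks the C9 oxygen until step 18 and keeps it from lactonising onto the later carboxyl group.

**Step 8**
Reactants: 12 (S)-4-[(tert-butyldimethylsilyl)oxy]-2-[(Z)-oct-2-en-1-yl]cyclopent-2-en-1-one
Product: 13 (1R,4S)-4-[(tert-butyldimethylsilyl)oxy]-2-[(Z)-oct-2-en-1-yl]cyclopent-2-en-1-ol (cis)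
Conditions: NaBH4, CeCl3·7H2O, MeOH, −78 to −40 °C
Reagents that add atoms: none
Why: Luche reduction gives 1,2-reduction of the enone, and hydride should approach anti to the bulky silyloxy group so that the new C11 carbinol is cis to it.

**Step 9**
Reactants: 13 (1R,4S)-4-[(tert-butyldimethylsilyl)oxy]-2-[(Z)-oct-2-en-1-yl]cyclopent-2-en-1-ol
Product: 14 (1R,4S)-4-[(tert-butyldimethylsilyl)oxy]-2-[(Z)-oct-2-en-1-yl]cyclopent-2-en-1-yl acetate
Conditions: Ac2O, pyridine, DMAP (cat.), CH2Cl2, 0 °C to rt
Reagents that add atoms: acetic anhydride, CC(=O)OC(C)=O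
Why: Acylation of the secondary allylic alcohol under nucleophilic catalysis provides the allyl acetate needed for the ester enolate Claisen rearrangement without affecting a stereocentre.

**Step 10**
Reactants: 14 (1R,4S)-4-[(tert-butyldimethylsilyl)oxy]-2-[(Z)-oct-2-en-1-yl]cyclopent-2-en-1-yl acetate
Product: 17 2-[(1R,5S)-5-[(tert-butyldimethylsilyl)oxy]-2-[(Z)-oct-2-en-1-yl]cyclopent-2-en-1-yl]acetic acid, via silyl ketene acetal 15 (not isolated), via trimethylsilyl ester 16 (not isolated)
Conditions: LiN(i-Pr)2, Me3SiCl/Et3N (in situ trap), THF, −78 °C; then reflux; dilute aq. HCl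
Reagents that add atoms: none
Why: Ireland–Claisen rearrangement: the acetate enolate is trapped on oxygen as 15, which rearranges suprafacially through the boat-like [3,3] transition state imposed by the ring, so the new C7–C8 bond forms on the face that carried the C11 oxygen (cis to the C9 silyl ether), the C11 centre is traded for C8 (R) and the alkene moves to C11=C12; mild acid frees the acid from 16.

**Step 11**
Reactants: 17 2-[(1R,5S)-5-[(tert-butyldimethylsilyl)oxy]-2-[(Z)-oct-2-en-1-yl]cyclopent-2-en-1-yl]acetic acid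
Product: 19 (3aS,4S,6S,6aS)-4-[(tert-butyldimethylsilyl)oxy]-6-iodo-6a-[(Z)-oct-2-en-1-yl]hexahydro-2H-cyclopenta[b]furan-2-one (cis-fused, iodide trans to the lactone oxygen), via sodium carboxylate 18 (not isolated)
Conditions: NaHCO3, I2, KI, THF/H2O, 0 °C, dark
Reagents that add atoms: iodine, II
Why: Iodine forms an iodonium ion reversibly on the trisubstituted C11=C12 alkene, preferentially on the face opposite the C8 and C9 substituents, and the carboxylate of 18 opens it at C12 in an anti addition that makes the C12–O and C11–I bonds. The closest known reaction type is the iodolactonisation of γ,δ-unsaturated acids, in particular of cyclopent-2-enylacetic acids to cis-fused bicyclic lactones. The five-membered lactone ring (O–C6–C7–C8–C12) closes in the 5-exo-trig mode, and the one-carbon link C7 between C8 and the carboxyl carbon can only reach the ring face it stands on, so the fusion must be cis. C12 (S) is therefore controlled by C8, and C11 (S) by the anti opening of the iodonium ion, which places iodine trans to the lactone oxygen and antiperiplanar to a C10 hydrogen for step 12. The step needs Markovnikov attack at C12 and reaction at the ring alkene only: the fully substituted C12 carries the larger positive charge, attack at C11 would give a strained bridged six-membered lactone, and the C14=C15 alkene has no internal nucleophile within reach, so its reversible iodonium formation should lead nowhere.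

**Step 12**
Reactants: 19 the iodolactone
Product: 20 (3aS,4S,6aR)-4-[(tert-butyldimethylsilyl)oxy]-6a-[(Z)-oct-2-en-1-yl]-3,3a,4,6a-tetrahydro-2H-cyclopenta[b]furan-2-one
Conditions: DBU, toluene, 90 °C
Reagents that add atoms: none
Why: E2 dehydroiodination with an amidine base: C12 is quaternary, so the only β-hydrogens are on C10 and the one anti to iodide is removed, giving the C10=C11 alkene of the final enone.

**Step 13**
Reactants: 20 the unsaturated lactone
Product: 22 (3R,3aS,4S,6aR)-4-[(tert-butyldimethylsilyl)oxy]-3-hydroxy-6a-[(Z)-oct-2-en-1-yl]-3,3a,4,6a-tetrahydro-2H-cyclopenta[b]furan-2-one, via potassium enolate 21 (not isolated)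
Conditions: KN(SiMe3)2, THF, −78 °C; then 2-(phenylsulfonyl)-3-phenyloxaziridine, −78 °C; AcOH
Reagents that add atoms: 2-(phenylsulfonyl)-3-phenyloxaziridine, O=S(=O)(c1ccccc1)N1OC1c1ccccc1
Why: Enolate hydroxylation with an N-sulfonyloxaziridine (Davis oxidation): enolate 21 of the cis-fused lactone should be attacked on its convex face, away from the carbocycle and the C9 silyl ether that fill the concave face, which places the new hydroxyl cis to H8 and gives the C7 configuration of the target.

**Step 14**
Reactants: 22 the hydroxy lactone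
Product: 23 (3R,3aS,4S,6aR)-4-[(tert-butyldimethylsilyl)oxy]-6a-[(Z)-oct-2-en-1-yl]-3,3a,4,6a-tetrahydro-2H-cyclopenta[b]furan-2,3-diol (lactol, both anomers)
Conditions: i-Bu2AlH (2.5 equiv), CH2Cl2, −78 °C; aq. potassium sodium tartrate
Reagents that add atoms: none
Why: Low-temperature i-Bu2AlH reduction of a lactone stops at the lactol because the aluminium hemiacetal does not collapse at −78 °C; one extra equivalent is consumed by the free hydroxyl group.

**Step 15**
Reactants: 23 the lactol; 24 (4-carboxybutyl)triphenylphosphonium bromide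
Product: 26 (5Z,7S)-7-[(1S,2R,5S)-5-[(tert-butyldimethylsilyl)oxy]-2-hydroxy-2-[(Z)-oct-2-en-1-yl]cyclopent-3-en-1-yl]-7-hydroxyhept-5-enoic acid, via phosphorus ylide 25 (not isolated)
Conditions: 24, KN(SiMe3)2, THF, 0 °C; then 23, −78 °C to rt; aq. HCl to pH 4
Reagents that add atoms: none
Why: Wittig olefination of the ring-opened hydroxy aldehyde form of the lactol with the non-stabilised, lithium-free ylide 25 should form the cis-oxaphosphetane kinetically and hence the Z C5=C6 alkene, as in the olefination of prostaglandin lactols; C7 is not touched and C12 is released as the free tertiary alcohol.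

**Step 16**
Reactants: 26 the dihydroxy acid
Product: 27 methyl (5Z,7S)-7-[(1S,2R,5S)-5-[(tert-butyldimethylsilyl)oxy]-2-hydroxy-2-[(Z)-oct-2-en-1-yl]cyclopent-3-en-1-yl]-7-hydroxyhept-5-enoate
Conditions: Me3SiCHN2, MeOH/toluene, 0 °C
Reagents that add atoms: (trimethylsilyl)diazomethane, C[Si](C)(C)C=[N+]=[N-]
Why: O-Methylation with a diazoalkane proceeds by proton transfer from the acid and is selective for the carboxyl group over both alcohols.

**Step 17**
Reactants: 27 the dihydroxy methyl ester
Product: 28 methyl (5Z,7S)-7-acetoxy-7-[(1S,2R,5S)-5-[(tert-butyldimethylsilyl)oxy]-2-hydroxy-2-[(Z)-oct-2-en-1-yl]cyclopent-3-en-1-yl]hept-5-enoate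
Conditions: Ac2O, pyridine, DMAP (cat.), CH2Cl2, 0 °C
Reagents that add atoms: acetic anhydride, CC(=O)OC(C)=O
Why: Acylation discriminates by steric demand, so the secondary C7 alcohol should react under mild nucleophilic catalysis while the tertiary C12 alcohol stays free.

**Step 18**
Reactants: 28 the silyl ether acetate
Product: 29 methyl (5Z,7S)-7-acetoxy-7-[(1R,2R,5S)-2,5-dihydroxy-2-[(Z)-oct-2-en-1-yl]cyclopent-3-en-1-yl]hept-5-enoate
Conditions: HF·pyridine, pyridine, THF, 0 °C to rt
Reagents that add atoms: none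
Why: Fluoride-mediated desilylation in a buffered acidic medium removes the C9 silyl ether without the basic conditions that would favour acetyl migration from O7 to O9.

**Step 19**
Reactants: 29 the C9 alcohol
Product: 30 methyl (5Z,7S)-7-acetoxy-7-[(1R,2R)-2-hydroxy-2-[(Z)-oct-2-en-1-yl]-5-oxocyclopent-3-en-1-yl]hept-5-enoate
Conditions: Dess–Martin periodinane, CH2Cl2, 0 °C to rt
Reagents that add atoms: none
Why: Dess–Martin oxidation of the secondary allylic alcohol runs without base, so the β-acetoxy ketone formed should not lose acetic acid, and the tertiary alcohol cannot be oxidised.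

**Step 20**
Reactants: 30 the enone
Product: 31 7-acetoxy-7,8-dihydroiodovulone I (target)
Conditions: I2, pyridine, CH2Cl2, 0 °C to rt
Reagents that add atoms: iodine, II
Why: α-Iodination of the enone with iodine and pyridine (amine-mediated addition–elimination at C11/C10) should place iodine on C10 and leave the isolated Z alkenes untouched, as in the iodination of other 4,4-disubstituted cyclopentenones.

**Compound list**
1 | furfural | O=Cc1ccco1 | starting material
2 | propargyl bromide (3-bromoprop-1-yne) | BrCC#C | starting material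
3 | rac-1-(furan-2-yl)but-3-yn-1-ol | OC(CC#C)c1ccco1 | intermediate
4 | 1-iodopentane | CCCCCI | starting material
5 | dilithio derivative of 3 (lithium alkoxide and lithium acetylide) | [Li]C#CCC(O[Li])c1ccco1 | intermediate (not isolated)
6 | rac-1-(furan-2-yl)non-3-yn-1-ol | CCCCCC#CCC(O)c1ccco1 | intermediate
7 | rac-trans-4-hydroxy-5-(oct-2-yn-1-yl)cyclopent-2-en-1-one (racemic, one enantiomer drawn) | CCCCCC#CC[C@@H]1[C@@H](O)C=CC1=O | intermediate
8 | 3,4-dihydroxy-2-(oct-2-yn-1-yl)cyclopentan-1-one (racemic, diastereomer mixture) | CCCCCC#CCC1C(O)C(O)CC1=O | intermediate (not isolated)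
9 | rac-4-hydroxy-2-(oct-2-yn-1-yl)cyclopent-2-en-1-one | CCCCCC#CCC1=CC(O)CC1=O | intermediate
10 | rac-4-hydroxy-2-[(Z)-oct-2-en-1-yl]cyclopent-2-en-1-one | CCCCC/C=C\CC1=CC(O)CC1=O | intermediate
11 | (S)-4-hydroxy-2-[(Z)-oct-2-en-1-yl]cyclopent-2-en-1-one | CCCCC/C=C\CC1=C[C@@H](O)CC1=O | intermediate
12 | (S)-4-[(tert-butyldimethylsilyl)oxy]-2-[(Z)-oct-2-en-1-yl]cyclopent-2-en-1-one | CCCCC/C=C\CC1=C[C@@H](O[Si](C)(C)C(C)(C)C)CC1=O | intermediate
13 | (1R,4S)-4-[(tert-butyldimethylsilyl)oxy]-2-[(Z)-oct-2-en-1-yl]cyclopent-2-en-1-ol (cis) | CCCCC/C=C\CC1=C[C@@H](O[Si](C)(C)C(C)(C)C)C[C@H]1O | intermediate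
14 | (1R,4S)-4-[(tert-butyldimethylsilyl)oxy]-2-[(Z)-oct-2-en-1-yl]cyclopent-2-en-1-yl acetate | CCCCC/C=C\CC1=C[C@@H](O[Si](C)(C)C(C)(C)C)C[C@H]1OC(C)=O | intermediate
15 | trimethylsilyl ketene acetal of 14 | CCCCC/C=C\CC1=C[C@@H](O[Si](C)(C)C(C)(C)C)C[C@H]1OC(=C)O[Si](C)(C)C | intermediate (not isolated)
16 | trimethylsilyl ester of 17 | CCCCC/C=C\CC1=CC[C@H](O[Si](C)(C)C(C)(C)C)[C@@H]1CC(=O)O[Si](C)(C)C | intermediate (not isolated)
17 | 2-[(1R,5S)-5-[(tert-butyldimethylsilyl)oxy]-2-[(Z)-oct-2-en-1-yl]cyclopent-2-en-1-yl]acetic acid (acetic acid arm cis to the silyl ether) | CCCCC/C=C\CC1=CC[C@H](O[Si](C)(C)C(C)(C)C)[C@@H]1CC(=O)O | intermediate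
18 | sodium salt of 17 | CCCCC/C=C\CC1=CC[C@H](O[Si](C)(C)C(C)(C)C)[C@@H]1CC(=O)[O-].[Na+] | intermediate (not isolated)
19 | (3aS,4S,6S,6aS)-4-[(tert-butyldimethylsilyl)oxy]-6-iodo-6a-[(Z)-oct-2-en-1-yl]hexahydro-2H-cyclopenta[b]furan-2-one | CCCCC/C=C\C[C@]12OC(=O)C[C@H]1[C@@H](O[Si](C)(C)C(C)(C)C)C[C@@H]2I | intermediate
20 | (3aS,4S,6aR)-4-[(tert-butyldimethylsilyl)oxy]-6a-[(Z)-oct-2-en-1-yl]-3,3a,4,6a-tetrahydro-2H-cyclopenta[b]furan-2-one | CCCCC/C=C\C[C@]12OC(=O)C[C@H]1[C@@H](O[Si](C)(C)C(C)(C)C)C=C2 | intermediate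
21 | potassium enolate of 20 | CCCCC/C=C\C[C@]12OC([O-])=C[C@H]1[C@@H](O[Si](C)(C)C(C)(C)C)C=C2.[K+] | intermediate (not isolated)
22 | (3R,3aS,4S,6aR)-4-[(tert-butyldimethylsilyl)oxy]-3-hydroxy-6a-[(Z)-oct-2-en-1-yl]-3,3a,4,6a-tetrahydro-2H-cyclopenta[b]furan-2-one (hydroxyl on the convex face) | CCCCC/C=C\C[C@]12OC(=O)[C@H](O)[C@H]1[C@@H](O[Si](C)(C)C(C)(C)C)C=C2 | intermediate
23 | lactol of 22, (3R,3aS,4S,6aR)-configured 2,3-diol, both anomers | CCCCC/C=C\C[C@]12OC(O)[C@H](O)[C@H]1[C@@H](O[Si](C)(C)C(C)(C)C)C=C2 | intermediate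
24 | (4-carboxybutyl)triphenylphosphonium bromide | OC(=O)CCCC[P+](c1ccccc1)(c1ccccc1)c1ccccc1.[Br-] | starting material
25 | potassium 5-(triphenylphosphoranylidene)pentanoate (ylide) | [K+].[O-]C(=O)CCCC=P(c1ccccc1)(c1ccccc1)c1ccccc1 | intermediate (not isolated)
26 | (5Z,7S)-7-[(1S,2R,5S)-5-[(tert-butyldimethylsilyl)oxy]-2-hydroxy-2-[(Z)-oct-2-en-1-yl]cyclopent-3-en-1-yl]-7-hydroxyhept-5-enoic acid | CCCCC/C=C\C[C@@]1(O)C=C[C@H](O[Si](C)(C)C(C)(C)C)[C@@H]1[C@H](/C=C\CCCC(=O)O)O | intermediate
27 | methyl ester of 26 | CCCCC/C=C\C[C@@]1(O)C=C[C@H](O[Si](C)(C)C(C)(C)C)[C@@H]1[C@H](/C=C\CCCC(=O)OC)O | intermediate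
28 | methyl (5Z,7S)-7-acetoxy-7-[(1S,2R,5S)-5-[(tert-butyldimethylsilyl)oxy]-2-hydroxy-2-[(Z)-oct-2-en-1-yl]cyclopent-3-en-1-yl]hept-5-enoate | CCCCC/C=C\C[C@@]1(O)C=C[C@H](O[Si](C)(C)C(C)(C)C)[C@@H]1[C@H](/C=C\CCCC(=O)OC)OC(C)=O | intermediate
29 | methyl (5Z,7S)-7-acetoxy-7-[(1R,2R,5S)-2,5-dihydroxy-2-[(Z)-oct-2-en-1-yl]cyclopent-3-en-1-yl]hept-5-enoate | CCCCC/C=C\C[C@@]1(O)C=C[C@H](O)[C@@H]1[C@H](/C=C\CCCC(=O)OC)OC(C)=O | intermediate
30 | methyl (5Z,7S)-7-acetoxy-7-[(1R,2R)-2-hydroxy-2-[(Z)-oct-2-en-1-yl]-5-oxocyclopent-3-en-1-yl]hept-5-enoate | CCCCC/C=C\C[C@@]1(O)C=CC(=O)[C@@H]1[C@H](/C=C\CCCC(=O)OC)OC(C)=O | intermediate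
31 | 7-acetoxy-7,8-dihydroiodovulone I, methyl (5Z,7S)-7-acetoxy-7-[(1R,2S)-2-hydroxy-4-iodo-2-[(Z)-oct-2-en-1-yl]-5-oxocyclopent-3-en-1-yl]hept-5-enoate | CCCCC/C=C\C[C@@]1(O)C=C(I)C(=O)[C@@H]1[C@H](/C=C\CCCC(=O)OC)OC(C)=O | target

**Step count and risks**
Total step count: 20. Longest linear sequence: 20 steps (1 to 31); 2, 4 and 24 enter in steps 1, 2 and 15.

Steps most likely to fail:

Step 10. Self-condensation or C-silylation of the acetate enolate may outrun O-silylation, and the boat-like shift onto the ring face that carries the cis silyl ether may be slow enough for the ketene acetal to decompose. The fallback sets out from 13 and avoids the enolate altogether. Alcohol 13 is heated with triethyl orthoacetate and a catalytic amount of propionic acid at 140 °C with removal of ethanol (Johnson–Claisen rearrangement), which should give the ethyl ester F1 with the same suprafacial transfer. Saponification with LiOH in THF/MeOH/H2O and careful acidification then return the route to 17.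

Step 15. With a free hydroxyl group next to the masked aldehyde, the ylide may act mainly as a base: slow ring opening and olefination, migration of the silyl group from O9 to a neighbouring alkoxide, or epimerisation at C7. The fallback sets out from 22 and covers the C7 hydroxyl first. Silylation with Et3SiCl and imidazole in DMF should give the triethylsilyl ether F2. Reduction with i-Bu2AlH at −78 °C gives the lactol F3, olefination with ylide 25 gives the acid F4, and Me3SiCHN2 gives the methyl ester F5. Pyridinium p-toluenesulfonate in MeOH at 0 °C then removes the more labile triethylsilyl group only and returns the route to 27.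

Step 20. Under the amine that the iodination needs, the β-acetoxy ketone may lose acetic acid across C7–C8 (E1cB) and drain into the cross-conjugated dienone. The fallback sets out from 27 and introduces the acetate only after the halogen.
- The C7 alcohol is silylated with i-Pr3SiOTf and 2,6-lutidine at −78 °C to give the triisopropylsilyl ether F6.
- Buffered HF·pyridine removes the more labile tert-butyldimethylsilyl group at C9 to give the allylic alcohol F7.
- Dess–Martin oxidation gives the enone F8.
- Iodine and pyridine give the iodo enone F9; its β-silyloxy group is a poor leaving group.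
- Prolonged HF·pyridine frees the hydroxy iodo enone F10.
- A short, cold acetylation (Ac2O, pyridine, CH2Cl2, −20 °C) then returns the route to 31.

**Further compounds**
F1 | step 10 | ethyl 2-[(1R,5S)-5-[(tert-butyldimethylsilyl)oxy]-2-[(Z)-oct-2-en-1-yl]cyclopent-2-en-1-yl]acetate | CCCCC/C=C\CC1=CC[C@H](O[Si](C)(C)C(C)(C)C)[C@@H]1CC(=O)OCC
F2 | step 15 | triethylsilyl ether of 22 | CCCCC/C=C\C[C@]12OC(=O)[C@H](O[Si](CC)(CC)CC)[C@H]1[C@@H](O[Si](C)(C)C(C)(C)C)C=C2
F3 | step 15 | lactol from F2 (both anomers) | CCCCC/C=C\C[C@]12OC(O)[C@H](O[Si](CC)(CC)CC)[C@H]1[C@@H](O[Si](C)(C)C(C)(C)C)C=C2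
F4 | step 15 | 7-O-triethylsilyl ether of acid 26 | CCCCC/C=C\C[C@@]1(O)C=C[C@H](O[Si](C)(C)C(C)(C)C)[C@@H]1[C@H](/C=C\CCCC(=O)O)O[Si](CC)(CC)CC
F5 | step 15 | 7-O-triethylsilyl ether of methyl ester 27 | CCCCC/C=C\C[C@@]1(O)C=C[C@H](O[Si](C)(C)C(C)(C)C)[C@@H]1[C@H](/C=C\CCCC(=O)OC)O[Si](CC)(CC)CC
F6 | step 20 | 7-O-triisopropylsilyl ether of 27 | CCCCC/C=C\C[C@@]1(O)C=C[C@H](O[Si](C)(C)C(C)(C)C)[C@@H]1[C@H](/C=C\CCCC(=O)OC)O[Si](C(C)C)(C(C)C)C(C)C
F7 | step 20 | 9-hydroxy 7-O-triisopropylsilyl ether | CCCCC/C=C\C[C@@]1(O)C=C[C@H](O)[C@@H]1[C@H](/C=C\CCCC(=O)OC)O[Si](C(C)C)(C(C)C)C(C)C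
F8 | step 20 | 9-oxo 7-O-triisopropylsilyl ether (enone) | CCCCC/C=C\C[C@@]1(O)C=CC(=O)[C@@H]1[C@H](/C=C\CCCC(=O)OC)O[Si](C(C)C)(C(C)C)C(C)C
F9 | step 20 | 10-iodo enone 7-O-triisopropylsilyl ether | CCCCC/C=C\C[C@@]1(O)C=C(I)C(=O)[C@@H]1[C@H](/C=C\CCCC(=O)OC)O[Si](C(C)C)(C(C)C)C(C)C
F10 | step 20 | 7-hydroxy 10-iodo enone (deacetyl target) | CCCCC/C=C\C[C@@]1(O)C=C(I)C(=O)[C@@H]1[C@H](/C=C\CCCC(=O)OC)O
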